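**Strategy.** The upper flavan is cut across ring C. Its O-1 and C-4a sit on neighbouring carbons of the resorcinol-type ring A, and C-2, C-3 and C-4 are the three-carbon chain of a chalcone whose β-carbon carries epicatechin C-8. One chiral-acid-catalysed cascade joins 3-benzyloxyphenol to that chalcone: Friedel–Crafts conjugate addition forms C-4–C-4a and sets C-4, and cyclodehydration forms O-1–C-2, closing ring C as a 4H-chromene. The precursor is the E-enone from 8-formyl-penta-O-benzylepicatechin and 4-benzyloxyacetophenone. Every hydroxyl is a benzyl ether, so one hydrogenation then saturates C-2–C-3 opposite the C-4 aryl group and frees all seven hydroxyls.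

Key step: step 6

Remark: the epicatechin centres are too remote to predict which antipode of the chiral acid gives the 4S epimer. The (R)-acid is written; its mirror image would be used if a test run shows that it is the matched one (the two C-4 epimers are diastereomers and distinguishable by NMR and HPLC).

Remark: a BINOL phosphoric acid is judged too weak for this push–pull enone (trialkoxyaryl donor at the β-carbon, p-alkoxyaryl ketone), so the more acidic N-triflylphosphoramide of the same backbone is specified.

Remark: the 3-OH is benzylated as well, because a free alcohol would quench the organolithium in step 4 and compete for the acid in step 6. In steps 1 and 7 several like groups react in no fixed order, so no single intermediate is numbered there.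

Step 1
Reactants: 1 (−)-epicatechin
Product: 2 5,7,3',4'-tetra-O-benzylepicatechin
Conditions: BnBr (4.4 equiv), K2CO3 (5 equiv), DMF, 0 °C → rt, argon
Reagents that add atoms: benzyl bromide, BrCc1ccccc1
Why: Williamson etherification with a carbonate base alkylates the four phenols but not the secondary alcohol, and once the 4'-phenol is capped the B-ring quinone methide pathway that could epimerise C-2 is closed, so the 2R,3R centres are carried through unchanged.

Step 2
Reactants: 2 5,7,3',4'-tetra-O-benzylepicatechin
Product: 3 8-bromo-5,7,3',4'-tetra-O-benzylepicatechin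
Conditions: NBS (1.0 equiv), CH2Cl2, −78 °C → rt
Reagents that add atoms: N-bromosuccinimide, O=C1CCC(=O)N1Br
Why: Electrophilic aromatic bromination of the phloroglucinol-type ring A should occur at C-8, which is less shielded than C-6 between two benzyloxy groups, and the cold neutral conditions leave the benzyl ethers and the free 3-OH untouched.

Step 3
Reactants: 3 8-bromo-5,7,3',4'-tetra-O-benzylepicatechin
Product: 4 8-bromo-3,5,7,3',4'-penta-O-benzylepicatechin
Conditions: NaH (1.5 equiv), BnBr (1.3 equiv), DMF, 0 °C → rt
Reagents that add atoms: benzyl bromide, BrCc1ccccc1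
Why: Williamson etherification of the secondary alkoxide removes the only acidic proton before the organolithium step and turns the 3-oxygen into a benzyl ether that falls in the final hydrogenolysis, while the aryl bromide is inert to NaH.

Step 4
Reactants: 4 8-bromo-3,5,7,3',4'-penta-O-benzylepicatechin
Product: 7 8-formyl-3,5,7,3',4'-penta-O-benzylepicatechin, via 8-lithio arene 5 (not isolated), via lithium hemiaminal alkoxide 6 (not isolated)
Conditions: n-BuLi (1.1 equiv), THF, −78 °C; DMF (5 equiv), −78 → 0 °C; H2O
Reagents that add atoms: N,N-dimethylformamide, CN(C)C=O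
Why: Bromine–lithium exchange at −78 °C is much faster than deprotonation next to the benzyl ether oxygens, and the aryllithium adds to DMF (Bouveault formylation) to give a tetrahedral adduct that releases the aldehyde only on aqueous work-up, so no over-addition occurs.

Step 5
Reactants: 7 8-formyl-3,5,7,3',4'-penta-O-benzylepicatechin; 8 4-benzyloxyacetophenone
Product: 10 (E)-1-(4-benzyloxyphenyl)-3-(penta-O-benzylepicatechin-8-yl)prop-2-en-1-one, via aldol adduct 9 (not isolated)
Conditions: 8 (1.5 equiv), KOH (50% aq.), THF/EtOH, rt → 40 °C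
Reagents that add atoms: none
Why: Claisen–Schmidt condensation, in which only the acetophenone can enolise, its enolate adds to the non-enolisable aldehyde and E1cB loss of hydroxide from the aldol gives the thermodynamically favoured E-enone, while the ether-protected epicatechin unit is stable to hydroxide.

Step 6
Reactants: 10 (E)-1-(4-benzyloxyphenyl)-3-(penta-O-benzylepicatechin-8-yl)prop-2-en-1-one; 11 3-benzyloxyphenol
Product: 14 (4S)-7-benzyloxy-2-(4-benzyloxyphenyl)-4-(penta-O-benzylepicatechin-8-yl)-4H-chromene, via Friedel–Crafts ketone 12 (not isolated), via cyclic hemiketal 13 (not isolated)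
Conditions: 11 (3 equiv), (R)-3,3'-bis(2,4,6-triisopropylphenyl)-1,1'-binaphthyl-2,2'-diyl N-triflylphosphoramide (10 mol%), 5 Å MS, toluene, 0 °C → rt; then Et3N
Reagents that add atoms: none
Why: Proposed new method: the strong chiral Brønsted acid activates the enone through its carbonyl oxygen while a basic oxygen of the same catalyst binds the phenolic OH, so the phenol carbon ortho to OH and para to OBn adds to the β-carbon inside the chiral ion pair (Friedel–Crafts conjugate addition) to give ketone 12; the freed phenol then closes ring C by 6-exo-trig attack on the ketone (hemiketal 13), and acid-assisted loss of water through the 2-aryl oxocarbenium ion gives the conjugated enol ether 14. The closest known reactions are chiral Brønsted acid-catalysed Friedel–Crafts/cyclodehydration cascades of naphthols and electron-rich phenols with activated enones (β,γ-unsaturated α-keto esters) that give 4H-chromenes, and the achiral acid-mediated condensation of resorcinol-type phenols with chalcones; an enantioselective version with a plain chalcone carrying a 2,6-dioxygenated aryl group at the β-carbon has not been shown. The new stereocentre C-4 is set by the catalyst pocket, because C-2 and C-3 of the epicatechin unit lie too far from the β-carbon to bias its faces reliably. The step needs ortho regioselectivity on the phenol, which is secured by the hydrogen bond between the phenolic OH and the catalyst and by the fact that only the ortho adduct can cyclise, attack para to OH being reversible under the acid. The sieves take up the water so that dehydration is pulled to completion, and the excess of phenol keeps the free C-6 of the epicatechin ring from competing as a nucleophile.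

Step 7
Reactants: 14 (4S)-7-benzyloxy-2-(4-benzyloxyphenyl)-4-(penta-O-benzylepicatechin-8-yl)-4H-chromene
Product: 15 (2R,3R)-2-(3,4-dihydroxyphenyl)-8-[(2S,4S)-7-hydroxy-2-(4-hydroxyphenyl)chroman-4-yl]chromane-3,5,7-triol (target)
Conditions: H2 (1 atm), Pd(OH)2/C, THF/MeOH 1:1, rt
Reagents that add atoms: none
Why: Heterogeneous hydrogenation should add both hydrogens to C-2 and C-3 from the face of the enol ether opposite the bulky C-4 aryl group, which places H-2 cis to H-4 and so sets C-2 as S (2,4-cis), and the same catalyst cleaves the seven benzyl ethers by hydrogenolysis.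

**Compound list**

1 | (−)-epicatechin, (2R,3R)-2-(3,4-dihydroxyphenyl)chromane-3,5,7-triol | Oc1cc(O)c2c(c1)O[C@H](c1ccc(O)c(O)c1)[C@H](O)C2 | starting material
2 | 5,7,3',4'-tetra-O-benzylepicatechin, (2R,3R)-5,7-bis(benzyloxy)-2-[3,4-bis(benzyloxy)phenyl]chroman-3-ol | c9ccccc9COc1cc(OCc9ccccc9)c2c(c1)O[C@H](c1ccc(OCc9ccccc9)c(OCc9ccccc9)c1)[C@H](O)C2 | intermediate
3 | 8-bromo-5,7,3',4'-tetra-O-benzylepicatechin (2R,3R) | Brc1c(OCc9ccccc9)cc(OCc9ccccc9)c2c1O[C@H](c1ccc(OCc9ccccc9)c(OCc9ccccc9)c1)[C@H](O)C2 | intermediate
4 | 8-bromo-3,5,7,3',4'-penta-O-benzylepicatechin (2R,3R) | Brc1c(OCc9ccccc9)cc(OCc9ccccc9)c2c1O[C@H](c1ccc(OCc9ccccc9)c(OCc9ccccc9)c1)[C@H](OCc9ccccc9)C2 | intermediate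
5 | 8-lithio-3,5,7,3',4'-penta-O-benzylepicatechin (aryllithium formed in the flask) | [Li]c1c(OCc9ccccc9)cc(OCc9ccccc9)c2c1O[C@H](c1ccc(OCc9ccccc9)c(OCc9ccccc9)c1)[C@H](OCc9ccccc9)C2 | intermediate
6 | lithium alkoxide of the 8-[(dimethylamino)(hydroxy)methyl] adduct of penta-O-benzylepicatechin (new carbinol centre undefined, formed in the flask) | [Li]OC(N(C)C)c1c(OCc9ccccc9)cc(OCc9ccccc9)c2c1O[C@H](c1ccc(OCc9ccccc9)c(OCc9ccccc9)c1)[C@H](OCc9ccccc9)C2 | intermediate
7 | 8-formyl-3,5,7,3',4'-penta-O-benzylepicatechin, (2R,3R)-3,5,7-tris(benzyloxy)-2-[3,4-bis(benzyloxy)phenyl]chromane-8-carbaldehyde | O=Cc1c(OCc9ccccc9)cc(OCc9ccccc9)c2c1O[C@H](c1ccc(OCc9ccccc9)c(OCc9ccccc9)c1)[C@H](OCc9ccccc9)C2 | intermediate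
8 | 4-benzyloxyacetophenone | CC(=O)c1ccc(OCc2ccccc2)cc1 | starting material
9 | aldol adduct, 1-[4-(benzyloxy)phenyl]-3-hydroxy-3-(penta-O-benzylepicatechin-8-yl)propan-1-one (carbinol centre undefined, formed in the flask) | O=C(CC(O)c3c(OCc9ccccc9)cc(OCc9ccccc9)c4c3O[C@H](c3ccc(OCc9ccccc9)c(OCc9ccccc9)c3)[C@H](OCc9ccccc9)C4)c1ccc(OCc9ccccc9)cc1 | intermediate
10 | (E)-1-(4-benzyloxyphenyl)-3-(penta-O-benzylepicatechin-8-yl)prop-2-en-1-one | O=C(/C=C/c3c(OCc9ccccc9)cc(OCc9ccccc9)c4c3O[C@H](c3ccc(OCc9ccccc9)c(OCc9ccccc9)c3)[C@H](OCc9ccccc9)C4)c1ccc(OCc9ccccc9)cc1 | intermediate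
11 | 3-benzyloxyphenol | Oc1cccc(OCc2ccccc2)c1 | starting material
12 | (3S)-3-[4-(benzyloxy)-2-hydroxyphenyl]-1-[4-(benzyloxy)phenyl]-3-(penta-O-benzylepicatechin-8-yl)propan-1-one (formed in the flask) | O=C(C[C@H](c3c(OCc9ccccc9)cc(OCc9ccccc9)c4c3O[C@H](c3ccc(OCc9ccccc9)c(OCc9ccccc9)c3)[C@H](OCc9ccccc9)C4)c3ccc(OCc9ccccc9)cc3O)c1ccc(OCc9ccccc9)cc1 | intermediate
13 | (4S)-7-(benzyloxy)-2-[4-(benzyloxy)phenyl]-4-(penta-O-benzylepicatechin-8-yl)chroman-2-ol (C-2 undefined, formed in the flask) | OC1(c2ccc(OCc9ccccc9)cc2)C[C@H](c3c(OCc9ccccc9)cc(OCc9ccccc9)c4c3O[C@H](c3ccc(OCc9ccccc9)c(OCc9ccccc9)c3)[C@H](OCc9ccccc9)C4)c2ccc(OCc9ccccc9)cc2O1 | intermediate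
14 | (4S)-7-benzyloxy-2-(4-benzyloxyphenyl)-4-(penta-O-benzylepicatechin-8-yl)-4H-chromene | c9ccccc9COc1ccc(C2=C[C@H](c3c(OCc9ccccc9)cc(OCc9ccccc9)c4c3O[C@H](c3ccc(OCc9ccccc9)c(OCc9ccccc9)c3)[C@H](OCc9ccccc9)C4)c3ccc(OCc9ccccc9)cc3O2)cc1 | intermediate
15 | (2R,3R)-2-(3,4-dihydroxyphenyl)-8-[(2S,4S)-7-hydroxy-2-(4-hydroxyphenyl)chroman-4-yl]chromane-3,5,7-triol | Oc1ccc([C@@H]2C[C@H](c3c(O)cc(O)c4c3O[C@H](c3ccc(O)c(O)c3)[C@H](O)C4)c3ccc(O)cc3O2)cc1 | target

**Step count.** Total: 7 steps. Longest linear sequence: 7 steps (1 → 15).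

**Steps most likely to fail**

Step 6. The deactivated enone may not be activated enough, face selection at the β-carbon may be poor, or the acid may reverse the C–C bond formation (retro-Friedel–Crafts through a flavylium ion) and scramble C-4. The fallback reverses the polarity of the C-4–C-8 union and uses known chemistry only. It sets out from 8 and from aryllithium 5 (made from 4 as in step 4). Acid condensation of 8 with commercial 4-(benzyloxy)-2-hydroxybenzaldehyde (O=Cc1ccc(OCc2ccccc2)cc1O) under HBF4·OEt2 in AcOH/EtOAc, the classical flavylium salt synthesis, should give 7-(benzyloxy)-2-[4-(benzyloxy)phenyl]chromenylium tetrafluoroborate F1. Addition of 5 to a suspension of F1 in THF at −78 °C should occur at C-4, as is usual for carbon nucleophiles on 2-arylbenzopyrylium salts. This would give 14 together with its 4R epimer; the two are diastereomers and would be separated by chromatography. The route is rejoined at 14.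

Step 7. Hydrogen may be delivered to the wrong face of the enol ether, or a benzylic C-2–O-1 bond may be opened by hydrogenolysis during the long exposure that the aliphatic 3-O-benzyl ether needs. The fallback separates the two events and sets out from 14. Homogeneous hydrogenation with [Ir(cod)(tBu-PHOX)]BArF (ligand antipode chosen to match the substrate) under H2 (50 bar) in CH2Cl2 leaves benzyl ethers alone. It should give (2S,4S)-7-benzyloxy-2-(4-benzyloxyphenyl)-4-(penta-O-benzylepicatechin-8-yl)flavan F2, from which any 2,4-trans isomer can be removed on silica. A short hydrogenolysis of F2 (H2, Pd(OH)2/C, THF/MeOH) then returns to the route at 15.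

Step 4. The aryllithium may be protonated, or metalation next to a benzyl ether oxygen followed by Wittig rearrangement may compete with formylation. The fallback avoids organolithium chemistry and sets out from 4. Suzuki–Miyaura coupling with potassium vinyltrifluoroborate (C=C[B-](F)(F)F.[K+]) using Pd(OAc)2/SPhos and Cs2CO3 in THF/H2O at 70 °C should give 8-vinyl-3,5,7,3',4'-penta-O-benzylepicatechin F3. Lemieux–Johnson cleavage of F3 (K2OsO4·2H2O cat., NaIO4, 2,6-lutidine, dioxane/H2O, rt) returns to the route at 7.

**Further compounds**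

F1 | step 6 | 7-(benzyloxy)-2-[4-(benzyloxy)phenyl]chromenylium tetrafluoroborate | [o+]1c(-c2ccc(OCc3ccccc3)cc2)ccc2ccc(OCc3ccccc3)cc12.F[B-](F)(F)F
F2 | step 7 | (2S,4S)-7-benzyloxy-2-(4-benzyloxyphenyl)-4-(penta-O-benzylepicatechin-8-yl)flavan | c9ccccc9COc1ccc([C@@H]2C[C@H](c3c(OCc9ccccc9)cc(OCc9ccccc9)c4c3O[C@H](c3ccc(OCc9ccccc9)c(OCc9ccccc9)c3)[C@H](OCc9ccccc9)C4)c3ccc(OCc9ccccc9)cc3O2)cc1
F3 | step 4 | 8-vinyl-3,5,7,3',4'-penta-O-benzylepicatechin | C=Cc1c(OCc9ccccc9)cc(OCc9ccccc9)c2c1O[C@H](c1ccc(OCc9ccccc9)c(OCc9ccccc9)c1)[C@H](OCc9ccccc9)C2
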